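Slowness is what these flasks have in common: target creeps up for hours, and the question is what a cold start costs.

the same everywhere: protic impurity 0.0215 M; catalyst 0.21 mM (in portions, 4)
- amber: starting material 0.0087 M; temperature −5 °C; run made earlier; portions every 40 min
- violet: starting material 0.026 M; temperature 6 °C; run made earlier; portions every 40 min
- Friday's: starting material 0.043 M; at −10 °C until 4.0 h, from then on at 10 °C; the portions of catalyst follow each other after 40 min, the first at the start; time 12 h
- Thursday's: starting material 0.010 M; at −10 °C throughout; the portions of catalyst follow each other after 40 min, the first at the start; time 12 h

- amber (time / h: target / %): 1.00: 0.6; 1.50: 1.5; 2.50: 2.1; 4.00: 5.6; 8.00: 12.2; 12.0: 18.4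
- violet (time / h: target / %): 0.417: 0.3; 1.00: 3.8; 2.00: 7.7; 2.50: 8.9; 5.00: 25.2

(each reading ± 1 percentage point)

- the earlier runs were read with a standard deviation of 1 percentage point
- on the list of suspects stand: catalyst + intermediate -> catalyst + target; starting material + protic impurity -> quenched substrate; target + catalyst <-> isomer of the product + catalyst; starting material -> intermediate

1. the winner by amount of target, in percent of the starting material charged; "neither" if no more than 2 percentage points parts them (Friday's / Thursday's / neither)
2. how much target is there at the end, in percent of the starting material charged: Friday's
3. how much target is there at the end, in percent of the starting material charged: Thursday's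

Two chemists read the same runs differently. Vera holds that each hour turns a fixed share of what remains, a share set by temperature, so she takes the climb c, the charge's share gained per hour, from the reading at 1.00 h to the last: 0.0162 h⁻¹ in the amber run and 0.0535 h⁻¹ in the violet run. Carrying that ratio evenly across the degrees gives 0.00940 h⁻¹ at −10 °C and 0.0826 h⁻¹ at 10 °C. Her measure is the clock sum S, each stretch's c times its hours added up, with the target's share reckoned as one minus exp(−S); for Friday's flask S is 0.699, which reads 50.3%, and for Thursday's flask S is 0.113, which reads 10.7%.

Tom holds that equal catalyst turns over a fixed molar amount per hour, whatever the charge, so the climb is a straight line in molarity, and between the amber and violet runs that molar climb rose 9.88 times. The amber and violet runs differ in charge and in temperature at once, and each of the two views reads its own number from them. Tom's line gives 60.0% for Friday's flask and 5.96% for Thursday's flask.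

The forecast sides with Vera's first-order reading and names Friday's, with 42% against 10%. Its figure for Friday's flask is lower than her bare sum, after “Allowing for some quench and isomerisation”.

The flask gives Friday's, with 45.8% of target in Friday's flask and 10.2% in Thursday's flask, and in both flasks these stand nearer to what S reads than to Tom's line . His straight line keeps the cold: Thursday's flask holds 4.79% at 6.00 h and about twice that at 12.0 h.

    catalyst + intermediate → catalyst + target (k = 129 M⁻¹ h⁻¹, Ea = 53.0 kJ mol⁻¹)
    starting material + protic impurity → quenched substrate (k = 7.92 M⁻¹ h⁻¹, Ea = 59.0 kJ mol⁻¹)
    target + catalyst ⇌ isomer of the product + catalyst, rate k3*[catalyst]*[target] forward; the back reaction follows from the equilibrium constant (K = 0.690, k = 1350 M⁻¹ h⁻¹, Ea = 36.0 kJ mol⁻¹, ΔH = −41.0 kJ mol⁻¹)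
    starting material → intermediate (k = 0.344 h⁻¹, Ea = 93.0 kJ mol⁻¹)
    (constants at −10 °C)

In Thursday's flask, intermediate under catalyst, pseudo-first-order with catalyst at 100% of its charge, has a half-life of 26 h at 12.0 h, far slower than the 2.0 h of starting material becoming intermediate. At the end, intermediate stands at 52.6% and starting material at 0.268%.

For a repeat of Thursday's flask at 15 °C, S is 1.71, which reads 81.9%; the computed flask gives 71.4% of target.

(The runs were generated by integration with constants of no real substance; noise was put on by code.)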